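**Retrosynthetic overview**

1. Locants (target): C1 = CH(OAc) bridge carbon, C2 = methyl bridgehead, C3, C4=C5 (C11 = CHO carbon on C5), C6 = bridgehead carrying C10 (CHO), C7 (side chain, methine C1'), C8, C9; ring A = C1–C6, ring B = C1, C2, C9, C8, C7, C6.
2. Feature used: in ring A, C5 lies between the quaternary C6 and the CH carbon C4, so C4 can be excised. Ring A then becomes a five-membered ring C1, C2, C3, C5, C6 held by a temporary C3–C5 bond, i.e. a bicyclo[3.2.1]octane-6,8-dione (ketones at C1 and C5), which trimethylsilyldiazomethane re-expands by one carbon with migration of C3.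
3. After the expansion: C5 ketone ⇒ enol triflate ⇒ C11 by carbonylation; C1 ketone ⇒ alcohol by hydride from the ring A side; C1 acetate; 1,4-diol C10/C11 ⇒ ene-dialdehyde.
4. Before it: C5–C6 bond and quaternary C6 by radical cyclisation of an epoxide-derived C6 radical onto the C5 aldehyde; quaternary C2 by Johnson–Claisen rearrangement from a C6 tertiary allylic alcohol; C10 by hydroxymethyl addition to the C6 enone.
5. Ring order: ring B first (from (R)-citronellal and methyl vinyl ketone, C7 set against C1' by enamine catalysis), then the five-membered ring, then ring A by enlargement of that ring.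

Key step: step 14

Remark on the chemistry: centres that later become sp2 (C2 in 6, C1 and C6 in 15–17, C1 and C5 in 18) need no control; the SMILES show the isomer expected (epoxide anti to the C2 arm) or leave the centre open. R stands for the (2R)-6-methylhept-5-en-2-yl side chain.

Step 1
Reactants: 1 (R)-citronellal; 2 methyl vinyl ketone
Product: 3 (2S)-2-[(2R)-6-methylhept-5-en-2-yl]-5-oxohexanal
Conditions: (S)-2-[methoxy(diphenyl)methyl]pyrrolidine (5 mol %), ethyl 3,4-dihydroxybenzoate (20 mol %), neat, 4 °C
Reagents that add atoms: none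
Why: Enamine-catalysed Michael addition of the aldehyde to the enone, in which the (S)-diarylprolinol ether shields one face of the E-enamine so that C8 should be attached to C7 with the 7S configuration next to the untouched C1' centre (catalyst control).

Step 2
Reactants: 3 keto aldehyde
Product: 5 (4S)-4-[(2R)-6-methylhept-5-en-2-yl]cyclohex-2-en-1-one, via ketol 4 (not isolated)
Conditions: KOH (0.1 M aq.), Bu4NOH (cat.), Et2O/THF, reflux
Reagents that add atoms: none
Why: Intramolecular aldol condensation (second half of a Robinson annulation): the ketone methyl carbon C1 adds to the aldehyde carbon C6 to give ketol 4, which dehydrates to the conjugated enone, and ring closure under dilute hydroxide should outrun epimerisation of the aldehyde α-carbon C7.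

Step 3
Reactants: 5 cyclohexenone
Product: 6 (4S)-1-methyl-4-R-cyclohex-2-en-1-ol (both carbinol epimers)
Conditions: MeLi, Et2O, −78 °C; then H2O
Reagents that add atoms: methyllithium [Li]C
Why: 1,2-Addition of methyllithium to the enone carbonyl C2 brings in the C2 methyl group, and the carbinol configuration is irrelevant because C2 becomes sp2 in step 4.

Step 4
Reactants: 6 tertiary allylic alcohol
Product: 7 (6S)-3-methyl-6-[(2R)-6-methylhept-5-en-2-yl]cyclohex-2-en-1-one
Conditions: [C5H5NH][CrO3Cl] (pyridinium chlorochromate), NaOAc, 4 Å MS, CH2Cl2, rt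
Reagents that add atoms: none
Why: Babler–Dauben oxidative transposition: the tertiary allylic chromate ester shifts [3,3] to the C6 chromate, which is oxidised to the ketone, so the oxygen moves to C6 next to C7 and the methyl-bearing C2 becomes the β-carbon, while the acetate buffer guards the now enolisable C7.

Step 5
Reactants: 7 enone
Product: 9 1-(hydroxymethyl)-3-methyl-6-R-cyclohex-2-en-1-ol (tertiary OH cis to R), via β-hydroxysilane 8 (not isolated)
Conditions: (iPrO)Me2SiCH2MgCl (from ClCH2SiMe2(OiPr), Mg, THF), THF, −78 → 0 °C; then KF, KHCO3, 30% H2O2, MeOH/THF, rt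
Reagents that add atoms: (isopropoxydimethylsilyl)methylmagnesium chloride CC(C)O[Si](C)(C)C[Mg]Cl; hydrogen peroxide OO
Why: Tamao nucleophilic hydroxymethylation (1,2-addition of the silylmethyl Grignard reagent to the β,β-disubstituted enone, then Tamao–Fleming oxidation of the C–Si bond), in which the bulky reagent should enter the C6 carbonyl from the equatorial direction, anti to the neighbouring pseudo-equatorial C7 side chain, leaving the tertiary hydroxyl cis to the side chain.

Step 6
Reactants: 9 diol
Product: 10 1-{[(tert-butyldimethylsilyl)oxy]methyl}-3-methyl-6-R-cyclohex-2-en-1-ol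
Conditions: TBSCl, imidazole, CH2Cl2, 0 °C
Reagents that add atoms: tert-butyldimethylsilyl chloride CC(C)(C)[Si](C)(C)Cl
Why: Selective silylation of the primary hydroxyl (the tertiary allylic alcohol is inert to TBSCl/imidazole), which keeps the 1,2-diol from being tied up as a cyclic orthoester in step 7.

Step 7
Reactants: 10 tertiary allylic alcohol; 11 triethyl orthoacetate
Product: 13 ethyl 2-{3-[(tert-butyldimethylsilyloxy)methyl]-1-methyl-4-R-cyclohex-2-en-1-yl}acetate (arm cis to R), via ketene acetal 12 (not isolated)
Conditions: MeC(OEt)3 (excess), EtCO2H (cat.), xylene, 140 °C, EtOH distilled off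
Reagents that add atoms: none
Why: Johnson–Claisen rearrangement: orthoester exchange at the C6 oxygen and loss of ethanol give ketene acetal 12, whose suprafacial [3,3] shift delivers the acetate arm (C3, C5) to C2 on the face that carried the C6–O bond, i.e. cis to the C7 side chain, creating the quaternary C2 and moving the double bond to C6=C1; the electron-withdrawing silyloxymethyl group should retard ionisation of the tertiary alcohol.

Step 8
Reactants: 13 silyl ether ester
Product: 14 ethyl 2-[3-(hydroxymethyl)-1-methyl-4-R-cyclohex-2-en-1-yl]acetate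
Conditions: Bu4NF, THF, 0 °C
Reagents that add atoms: none
Why: Fluoride cleavage of the primary silyl ether frees the allylic alcohol that must direct the epoxidation, and the hindered ethyl ester is untouched.

Step 9
Reactants: 14 allylic alcohol
Product: 15 epoxy alcohol (C1–C6 epoxide of 14, oxirane anti to the C2 arm)
Conditions: VO(acac)2 (cat.), tBuOOH, CH2Cl2, 0 °C → rt
Reagents that add atoms: tert-butyl hydroperoxide CC(C)(C)OO
Why: Hydroxyl-directed vanadium-catalysed epoxidation oxidises only the allylic-alcohol double bond C6=C1 and leaves the side-chain trisubstituted alkene alone; attack is expected anti to the axial C2 arm, but either face serves because C6 becomes a radical and C1 a ketone later.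

Step 10
Reactants: 15 epoxy alcohol
Product: 16 tert-butyldimethylsilyl ether of 15
Conditions: TBSCl, imidazole, DMF, rt
Reagents that add atoms: tert-butyldimethylsilyl chloride CC(C)(C)[Si](C)(C)Cl
Why: Silylation of the primary alcohol under mild, non-acidic conditions that neither open the epoxide nor induce epoxide migration, giving the protecting group carried through the ring expansion.

Step 11
Reactants: 16 epoxy ester
Product: 17 epoxy aldehyde (C5 = CHO)
Conditions: iBu2AlH (1.1 equiv), CH2Cl2, −78 °C; then aq. potassium sodium tartrate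
Reagents that add atoms: none
Why: Partial reduction of the ester with one equivalent of iBu2AlH stops at the tetrahedral aluminium hemiacetal, which gives the aldehyde on work-up, and the epoxide is inert at −78 °C.

Step 12
Reactants: 17 epoxy aldehyde
Product: 18 5-[(tert-butyldimethylsilyloxy)methyl]-1-methyl-4-R-bicyclo[3.2.1]octane-6,8-diol (OH at C1 and C5)
Conditions: Cp2TiCl2 (2.5 equiv), Mn, THF, rt (gives Cp2TiCl); slow addition of 17; then 1 M HCl
Reagents that add atoms: none
Why: Titanocene-mediated radical epoxide opening (Nugent–RajanBabu reaction) with 5-exo addition to an aldehyde, a known cyclisation of epoxy aldehydes to cycloalkanols: trivalent titanium (Cp2TiCl) cleaves the C6–O bond to the tertiary C6 radical, which adds to the C5 aldehyde and is trapped by a second Cp2TiCl, closing the ring C1, C2, C3, C5, C6 and fixing the quaternary C6 with C5 cis to the C2 arm because the two-carbon tether reaches only that face.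

Step 13
Reactants: 18 bicyclic diol
Product: 19 5-[(tert-butyldimethylsilyloxy)methyl]-1-methyl-4-R-bicyclo[3.2.1]octane-6,8-dione
Conditions: Dess–Martin periodinane, NaHCO3, CH2Cl2, rt
Reagents that add atoms: none
Why: Dess–Martin oxidation of both secondary alcohols converges all carbinol isomers of 18 to the single 1,3-diketone, which cannot enolise at the bridgehead C6 and so has no route to epimerisation or β-elimination.

Step 14
Reactants: 19 bicyclo[3.2.1]octane-6,8-dione; 20 trimethylsilyldiazomethane
Product: 22 1-[(tert-butyldimethylsilyloxy)methyl]-5-methyl-8-R-bicyclo[3.3.1]nonane-2,9-dione, via α-silyl ketone 21 (not isolated)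
Conditions: BF3·OEt2 (promoter), CH2Cl2, −78 → −30 °C; then 1 M HCl, THF, 0 °C
Reagents that add atoms: none
Why: BF3 coordinates to the C5 carbonyl oxygen, the nucleophilic diazo carbon of 20 attacks C5, and the diazonium alkoxide expels dinitrogen while the C3–C5 bond migrates onto the incoming carbon, which thereby becomes C4 between C3 and C5 (α-silyl ketone 21); acid work-up replaces silicon by hydrogen. The closest known reaction type is the Lewis acid-promoted Tiffeneau–Demjanov-type one-carbon homologation of cyclic ketones with trimethylsilyldiazomethane, as applied to bicyclo[2.2.1]heptanone to bicyclo[3.2.1]octanone enlargements. Ring A is not closed from a chain but arises by enlargement of the five-membered ring C1, C2, C3, C5, C6, the new bonds C3–C4 and C4–C5 taking the place of the temporary C3–C5 bond with relief of cyclopentanone eclipsing strain. No stereocentre of the product is created, since the silyl-bearing C4 of 21 ends as CH2 and C2, C6 and C7 are not touched. The step needs attack at C5 and not C1, and migration of C3 and not C6: the C1 carbonyl sits between the fully substituted C2 and C6 and is screened from the reagent, and the methylene C3 is a far better migrating group here than C6, which is quaternary and carries the C1 acyl group. A second insertion is held back because the carbonyl of 21 is flanked by the silylated C4 and the quaternary C6.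

Step 15
Reactants: 22 bicyclo[3.3.1]nonane-2,9-dione
Product: 23 C5 enol triflate (C4=C5–OTf, C1 ketone kept)
Conditions: KN(SiMe3)2, THF, −78 °C; PhNTf2, −78 → 0 °C
Reagents that add atoms: N-phenylbis(trifluoromethanesulfonimide) O=S(=O)(N(c1ccccc1)S(=O)(=O)C(F)(F)F)C(F)(F)F
Why: Enolate O-triflation: the non-nucleophilic amide base can deprotonate only at C4, since C6 is quaternary and C1 has no α-hydrogen, so the C5 enolate is formed regiospecifically and trapped as the C4=C5 enol triflate.

Step 16
Reactants: 23 enol triflate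
Product: 24 methyl ester at C5 (C11 = CO2Me on C4=C5, C1 ketone kept)
Conditions: Pd(OAc)2 (cat.), PPh3, CO (1 atm), MeOH, Et3N, DMF, 60 °C
Reagents that add atoms: carbon monoxide [C-]#[O+]; methanol CO
Why: Palladium-catalysed methoxycarbonylation of the enol triflate (oxidative addition of zerovalent palladium formed in situ, CO insertion, methanolysis) installs C11 on C5 with the C4=C5 double bond already in place.

Step 17
Reactants: 24 keto ester
Product: 25 diol (C1–OH on the ring B side, C11 allylic alcohol, C10 still OTBS)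
Conditions: LiAlH4, Et2O, −78 → 0 °C; then H2O
Reagents that add atoms: none
Why: LiAlH4 reduces the conjugated ester to the allylic alcohol and the C1 ketone to the alcohol, and hydride should reach C1 from the ring A side, where C4 and C5 are sp2 and only one pseudo-axial C3–H intervenes, instead of past the axial hydrogens at C7 and C9 of ring B, which places the hydroxyl on the ring B side as in the target.

Step 18
Reactants: 25 diol
Product: 26 C10,C11-bis(tert-butyldimethylsilyl) ether with free C1–OH
Conditions: TBSCl, imidazole, CH2Cl2, 0 °C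
Reagents that add atoms: tert-butyldimethylsilyl chloride CC(C)(C)[Si](C)(C)Cl
Why: Silylation of the primary allylic hydroxyl only (the C1 hydroxyl between two quaternary carbons does not react), so that C1 can be acetylated alone and both primary positions carry the same fluoride-labile group.

Step 19
Reactants: 26 C1 alcohol
Product: 27 C1 acetate of 26
Conditions: Ac2O, DMAP, pyridine, 40 °C
Reagents that add atoms: acetic anhydride CC(=O)OC(C)=O
Why: DMAP-catalysed acetylation of the hindered secondary C1 alcohol, done before any aldehyde is present so that no base-sensitive carbonyl group is exposed to the acylation conditions.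

Step 20
Reactants: 27 acetate bis-silyl ether
Product: 28 C1 acetate 1,4-diol (C10–OH and C11–OH free)
Conditions: HF·pyridine, pyridine, THF, 0 °C → rt
Reagents that add atoms: none
Why: Fluoride cleavage of both primary silyl ethers under buffered, weakly acidic conditions, chosen so that the C1 acetate is neither cleaved nor moved to the neighbouring C10 hydroxyl.

Step 21
Reactants: 28 diol acetate
Product: 29 target CNP0299929.2
Conditions: (COCl)2, DMSO, CH2Cl2, −78 °C; Et3N, −78 → 0 °C
Reagents that add atoms: none
Why: Swern oxidation activates both primary hydroxyls as alkoxysulfonium ions before base is added, so the 1,4-diol goes straight to the ene-dialdehyde without passing through a hydroxy aldehyde that would close to a lactol and be oxidised to a lactone; C6 has no α-hydrogen, so neither epimerisation nor loss of the β-acetate can follow.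

**Compound list**

1 | (R)-citronellal, (3R)-3,7-dimethyloct-6-enal | O=CC[C@H](C)CCC=C(C)C | starting material
2 | methyl vinyl ketone (but-3-en-2-one) | CC(=O)C=C | starting material
3 | (2S)-2-[(2R)-6-methylhept-5-en-2-yl]-5-oxohexanal | O=C[C@@H](CCC(C)=O)[C@H](C)CCC=C(C)C | intermediate
4 | 3-hydroxy-4-[(2R)-6-methylhept-5-en-2-yl]cyclohexan-1-one (aldol adduct, carbinol centre open) | O=C1CC(O)[C@H]([C@H](C)CCC=C(C)C)CC1 | intermediate (not isolated)
5 | (4S)-4-[(2R)-6-methylhept-5-en-2-yl]cyclohex-2-en-1-one | O=C1C=C[C@H]([C@H](C)CCC=C(C)C)CC1 | intermediate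
6 | (4S)-1-methyl-4-[(2R)-6-methylhept-5-en-2-yl]cyclohex-2-en-1-ol (both carbinol epimers) | CC1(O)C=C[C@H]([C@H](C)CCC=C(C)C)CC1 | intermediate
7 | (6S)-3-methyl-6-[(2R)-6-methylhept-5-en-2-yl]cyclohex-2-en-1-one | CC1=CC(=O)[C@H]([C@H](C)CCC=C(C)C)CC1 | intermediate
8 | 1-{[dimethyl(propan-2-yloxy)silyl]methyl}-3-methyl-6-R-cyclohex-2-en-1-ol, OH cis to R | CC(C)O[Si](C)(C)C[C@]1(O)C=C(C)CC[C@H]1[C@H](C)CCC=C(C)C | intermediate (not isolated)
9 | 1-(hydroxymethyl)-3-methyl-6-R-cyclohex-2-en-1-ol, tertiary OH cis to R | OC[C@]1(O)C=C(C)CC[C@H]1[C@H](C)CCC=C(C)C | intermediate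
10 | 1-{[(tert-butyldimethylsilyl)oxy]methyl}-3-methyl-6-R-cyclohex-2-en-1-ol, OH cis to R | CC(C)(C)[Si](C)(C)OC[C@]1(O)C=C(C)CC[C@H]1[C@H](C)CCC=C(C)C | intermediate
11 | triethyl orthoacetate (1,1,1-triethoxyethane) | CCOC(C)(OCC)OCC | starting material
12 | 1-ethoxyvinyl ether of 10 (mixed ketene acetal on the C6 oxygen) | C=C(OCC)O[C@@]1(CO[Si](C)(C)C(C)(C)C)C=C(C)CC[C@H]1[C@H](C)CCC=C(C)C | intermediate (not isolated)
13 | ethyl 2-{3-[(tert-butyldimethylsilyloxy)methyl]-1-methyl-4-R-cyclohex-2-en-1-yl}acetate, arm cis to R | CCOC(=O)C[C@]1(C)C=C(CO[Si](C)(C)C(C)(C)C)[C@H]([C@H](C)CCC=C(C)C)CC1 | intermediate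
14 | ethyl 2-[3-(hydroxymethyl)-1-methyl-4-R-cyclohex-2-en-1-yl]acetate | CCOC(=O)C[C@]1(C)C=C(CO)[C@H]([C@H](C)CCC=C(C)C)CC1 | intermediate
15 | C1–C6 epoxide of 14 (epoxy alcohol, oxirane anti to the C2 arm) | CCOC(=O)C[C@]1(C)[C@H]2O[C@@]2(CO)[C@H]([C@H](C)CCC=C(C)C)CC1 | intermediate
16 | tert-butyldimethylsilyl ether of 15 | CCOC(=O)C[C@]1(C)[C@H]2O[C@@]2(CO[Si](C)(C)C(C)(C)C)[C@H]([C@H](C)CCC=C(C)C)CC1 | intermediate
17 | epoxy aldehyde (ester of 16 reduced to CHO at C5) | O=CC[C@]1(C)[C@H]2O[C@@]2(CO[Si](C)(C)C(C)(C)C)[C@H]([C@H](C)CCC=C(C)C)CC1 | intermediate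
18 | 5-[(tert-butyldimethylsilyloxy)methyl]-1-methyl-4-R-bicyclo[3.2.1]octane-6,8-diol (C5 carbinol open) | O[C@@H]1[C@@]2(C)CC(O)[C@]1(CO[Si](C)(C)C(C)(C)C)[C@H]([C@H](C)CCC=C(C)C)CC2 | intermediate
19 | 5-[(tert-butyldimethylsilyloxy)methyl]-1-methyl-4-R-bicyclo[3.2.1]octane-6,8-dione (ketones at C1 and C5) | O=C1[C@@]2(C)CC(=O)[C@]1(CO[Si](C)(C)C(C)(C)C)[C@H]([C@H](C)CCC=C(C)C)CC2 | intermediate
20 | trimethylsilyldiazomethane | C[Si](C)(C)C=[N+]=[N-] | starting material
21 | 3-(trimethylsilyl) derivative of 22 (silicon on C4) | O=C1[C@@]2(C)CC([Si](C)(C)C)C(=O)[C@]1(CO[Si](C)(C)C(C)(C)C)[C@H]([C@H](C)CCC=C(C)C)CC2 | intermediate (not isolated)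
22 | 1-[(tert-butyldimethylsilyloxy)methyl]-5-methyl-8-R-bicyclo[3.3.1]nonane-2,9-dione (ketones at C5 and C1) | O=C1[C@@]2(C)CCC(=O)[C@]1(CO[Si](C)(C)C(C)(C)C)[C@H]([C@H](C)CCC=C(C)C)CC2 | intermediate
23 | 1-[(tert-butyldimethylsilyloxy)methyl]-5-methyl-9-oxo-8-R-bicyclo[3.3.1]non-2-en-2-yl trifluoromethanesulfonate | O=C1[C@@]2(C)CC=C(OS(=O)(=O)C(F)(F)F)[C@]1(CO[Si](C)(C)C(C)(C)C)[C@H]([C@H](C)CCC=C(C)C)CC2 | intermediate
24 | methyl 1-[(tert-butyldimethylsilyloxy)methyl]-5-methyl-9-oxo-8-R-bicyclo[3.3.1]non-2-ene-2-carboxylate | O=C1[C@@]2(C)CC=C(C(=O)OC)[C@]1(CO[Si](C)(C)C(C)(C)C)[C@H]([C@H](C)CCC=C(C)C)CC2 | intermediate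
25 | diol: C1–OH (ring B side), C11–OH, C10–OTBS | O[C@@H]1[C@@]2(C)CC=C(CO)[C@]1(CO[Si](C)(C)C(C)(C)C)[C@H]([C@H](C)CCC=C(C)C)CC2 | intermediate
26 | C10,C11-bis(tert-butyldimethylsilyl) ether, free C1–OH | O[C@@H]1[C@@]2(C)CC=C(CO[Si](C)(C)C(C)(C)C)[C@]1(CO[Si](C)(C)C(C)(C)C)[C@H]([C@H](C)CCC=C(C)C)CC2 | intermediate
27 | C1 acetate of 26 | CC(=O)O[C@@H]1[C@@]2(C)CC=C(CO[Si](C)(C)C(C)(C)C)[C@]1(CO[Si](C)(C)C(C)(C)C)[C@H]([C@H](C)CCC=C(C)C)CC2 | intermediate
28 | C1 acetate with free C10–OH and C11–OH (1,4-diol) | CC(=O)O[C@@H]1[C@@]2(C)CC=C(CO)[C@]1(CO)[C@H]([C@H](C)CCC=C(C)C)CC2 | intermediate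
29 | CNP0299929.2 | CC(=O)O[C@@H]1[C@@]2(C)CC=C(C=O)[C@]1(C=O)[C@H]([C@H](C)CCC=C(C)C)CC2 | target

Total step count: 21. Longest linear sequence: 21 steps (1 to 29, fully linear).

**Steps most likely to fail**

Step 14 (ring expansion). The diazo reagent may add to the C1 carbonyl, C6 may migrate instead of C3, the betaine may close to an epoxide or fragment in the retro-Claisen sense, or BF3 may strip the silyl ether. The fallback uses a known siloxycyclopropane ring enlargement whose regiochemistry is fixed by enolisation. It sets out from 19: TMSOTf/Et3N gives the C5 trimethylsilyl enol ether F1, which can form only towards C3. Et2Zn/CH2I2 cyclopropanates this electron-rich double bond to the siloxycyclopropane F2. FeCl3 in DMF cleaves the C3–C5 bond oxidatively to the ring-enlarged β-chloro ketone F3, and NaOAc in MeOH eliminates HCl to the enone F4 (C3=C4–C5=O). Conjugate reduction with LiBH(sBu)3 and trapping of the C5 enolate with PhNTf2 returns to the route at enol triflate 23.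

Step 12 (radical ring closure). The C6 radical may be reduced or quenched before it cyclises, the addition to the carbonyl may revert, or the radical may attack the side-chain alkene. The fallback closes the ring by an ionic aldol addition and turns the premature reduction into the plan. It sets out from 16: Cp2TiCl (from Cp2TiCl2/Mn) with 1,4-cyclohexadiene opens the epoxide reductively to the C1 alcohol F5. LiAlH4 gives the diol F6, and Dess–Martin oxidation gives the keto aldehyde F7. K2CO3 in MeOH effects intramolecular aldol addition of the C6 enolate to the C5 aldehyde, giving the ketol F8. Dess–Martin oxidation of F8 returns to the route at 19.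

Step 7 (Johnson–Claisen rearrangement, together with the facial selectivity of step 5 that it transmits). The hindered tertiary allylic alcohol may exchange slowly or dehydrate, the silyl ether may be lost, or the wrong carbinol epimer may carry the arm to the wrong face of C2. The fallback sets C2 by conjugate addition instead of carbonyl addition plus [3,3] shift. It sets out from enone 7: TiCl4-promoted Mukaiyama–Michael addition of 1-ethoxy-1-(trimethylsilyloxy)ethene places the acetate arm on C2 by axial attack, giving the keto ester F9. LiN(SiMe3)2 then PhNTf2 gives the less substituted enol triflate F10 (C6=C1). Stille coupling with Bu3SnCH2OH (Pd(PPh3)4, LiCl, dioxane) returns to the route at allylic alcohol 14.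

**Further compounds**

F1 | step 14 | C5 trimethylsilyl enol ether of 19 (C3=C5–OTMS) | O=C1[C@@]2(C)C=C(O[Si](C)(C)C)[C@]1(CO[Si](C)(C)C(C)(C)C)[C@H]([C@H](C)CCC=C(C)C)CC2
F2 | step 14 | siloxycyclopropane (C4 bridging C3 and C5) | O=C1[C@@]2(C)C3CC3(O[Si](C)(C)C)[C@]1(CO[Si](C)(C)C(C)(C)C)[C@H]([C@H](C)CCC=C(C)C)CC2
F3 | step 14 | ring-enlarged β-chloro ketone (Cl on C3) | O=C1[C@@]2(C)C(Cl)CC(=O)[C@]1(CO[Si](C)(C)C(C)(C)C)[C@H]([C@H](C)CCC=C(C)C)CC2
F4 | step 14 | enone (C3=C4–C5=O) of the bicyclo[3.3.1]nonane | O=C1[C@@]2(C)C=CC(=O)[C@]1(CO[Si](C)(C)C(C)(C)C)[C@H]([C@H](C)CCC=C(C)C)CC2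
F5 | step 12 | C1 alcohol with C6–H (reductively opened 16) | CCOC(=O)C[C@]1(C)[C@@H](O)C(CO[Si](C)(C)C(C)(C)C)[C@H]([C@H](C)CCC=C(C)C)CC1
F6 | step 12 | diol (C1–OH, C5–OH) | OCC[C@]1(C)[C@@H](O)C(CO[Si](C)(C)C(C)(C)C)[C@H]([C@H](C)CCC=C(C)C)CC1
F7 | step 12 | keto aldehyde (C1 ketone, C5 aldehyde) | O=CC[C@]1(C)C(=O)C(CO[Si](C)(C)C(C)(C)C)[C@H]([C@H](C)CCC=C(C)C)CC1
F8 | step 12 | bicyclic ketol (C1 ketone, C5–OH) | O=C1[C@@]2(C)CC(O)[C@]1(CO[Si](C)(C)C(C)(C)C)[C@H]([C@H](C)CCC=C(C)C)CC2
F9 | step 7 | ethyl 2-(1-methyl-3-oxo-4-R-cyclohexyl)acetate, arm cis to R | CCOC(=O)C[C@]1(C)CC(=O)[C@H]([C@H](C)CCC=C(C)C)CC1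
F10 | step 7 | C6 enol triflate of F9 (C6=C1) | CCOC(=O)C[C@]1(C)C=C(OS(=O)(=O)C(F)(F)F)[C@H]([C@H](C)CCC=C(C)C)CC1
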